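I drop the fitted curve and keep a ledger in turnovers: each mole of left-handed product is booked as one pass of the free catalyst and, on my assumption, one mole of solid reagent that first had to dissolve.

| flask | left-handed substrate | right-handed substrate | solid reagent | free catalyst | racemization catalyst | temperature | remark | time |
|---|---|---|---|---|---|---|---|---|
| zeta | 0.25 M | 0.25 M | 2 equiv | 15 mol% | 0.1 mol% | −10 °C | run made earlier |  |
| alpha | 0.25 M | 0.25 M | 2 equiv | 15 mol% | 0.15 mol% | 12 °C | run made earlier |  |
| delta | 0.25 M | 0.25 M | 2 equiv | 7.5 mol% | 0.2 mol% | −10 °C | run made earlier |  |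
| ash | 0.25 M | 0.25 M | 2.00 equiv | 15 mol% | 0.2 mol% | −20 °C |  | 12 h |
| larch | 0.25 M | 0.25 M | 2.00 equiv | 15 mol% | 0.2 mol% | 20 °C |  | 8.0 h |

| run | time / h | left-handed product / % |
|---|---|---|
| zeta | 0.667 | 0 |
| zeta | 0.833 | 0.3 |
| zeta | 1.33 | 0.1 |
| zeta | 2.00 | 0.6 |
| zeta | 3.00 | 1.3 |
| zeta | 5.00 | 2.6 |
| zeta | 8.00 | 5.8 |
| alpha | 0.200 | 0 |
| alpha | 0.250 | 0.2 |
| alpha | 0.417 | 0.2 |
| alpha | 0.667 | 0.1 |
| alpha | 1.00 | 0.3 |
| alpha | 1.50 | 1.1 |
| alpha | 2.50 | 3.0 |
| delta | 0.667 | 0 |
| delta | 2.00 | 0.1 |
| delta | 4.00 | 1.0 |
| delta | 5.00 | 1.5 |
| delta | 8.00 | 3.4 |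

(scatter of a reading: 0.3 percentage points)

- free catalyst is single-handed; left-handed substrate and right-handed substrate are mirror images of each other, charged as a racemate, each of them at the stated concentration
- as a solid, counted per litre of solution: solid reagent
- at the start none of the solid reagent is in solution

1. which of the two ends with the higher amount of left-handed product, in percent of the left-handed substrate and right-handed substrate together charged ("neither" if they lie within 2 percentage points) (ash / larch / neither)
2. left-handed product at the end, in percent of the left-handed substrate and right-handed substrate together charged, ash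
3. left-handed product at the end, in percent of the left-handed substrate and right-handed substrate together charged, larch

Charge: 2.00 equiv of solid reagent on left-handed substrate, which is one mole for each mole of the two substrates together, with none in solution at the start.

Delay: alpha's last step, run backwards, reaches zero at τ = 0.921 h.

Turnovers: N = 2 × (rise in left-handed product) / (free catalyst loading × time) = 0.253 h⁻¹, the turnover rate of left-handed product, read from alpha's last step, with a scatter of 0.3 percentage points on each end.

This is a faster count than the last step of zeta or delta gives. I assume dissolving is the rate-limiting step in larch and that it keeps alpha's pace at 20 °C. So larch books N(t − τ) = 1.79 turnovers: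

left-handed product, larch = N(t − τ) × loading / 2 = 13.4%

For ash the same line gives 21.0%, more than the 6% of the forecast, so I keep the forecast's number there.

The forecast says larch, with 6% for ash and 38% for larch, and reads the curves thus: “the solid reagent feeds in slowly, so the rate grows as it dissolves”. We part on larch: its number needs 5.07 turnovers.

Larch ends at 13.6% and ash at 4.97%, so larch ends higher. At 8.00 h in larch, partner, the dissolved form of the solid reagent, is made 1.02 times as fast as it is used up. At 4.00 h N(t − τ) gives 5.85%, and larch holds 6.37%.

    partner + free catalyst + left-handed substrate → free catalyst + left-handed product (k = 0.00160 M⁻² s⁻¹, Ea = 52.0 kJ mol⁻¹)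
    partner + free catalyst + right-handed substrate → free catalyst + right-handed product (k = 6.90 × 10⁻⁴ M⁻² s⁻¹, Ea = 41.0 kJ mol⁻¹)
    left-handed substrate + racemization catalyst ⇌ right-handed substrate + racemization catalyst, rate k3*[racemization catalyst]*[left-handed substrate] forward; the back reaction follows from the equilibrium constant (k = 0.0770 M⁻¹ s⁻¹, Ea = 41.0 kJ mol⁻¹)
    solid reagent ⇌ partner, rate k4*(cs4 - [partner]) while solid is left; crystals form when [partner] > cs4 (solubility = 0.130 M, k = 2.50 × 10⁻⁵ s⁻¹)
    (constants at −20 °C)

Larch read at 20 h is the second flask: N(t − τ) gives 36.2% of left-handed product. The computed flask holds 34.8%.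

The numbers in the tables were generated by integration with constants of no real substance, noise included.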